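The target comes from step 1, so I look for the concentration that sets the order of that step's rate, and that is [nucleophile].

electrophile 1.0 mM; protonated nucleophile 1.50 equiv; solid base 3.00 equiv; time 6.0 min

    electrophile + nucleophile → acid set free + target (k1 = 120 M⁻¹ s⁻¹)
    nucleophile + acid set free ⇌ protonated nucleophile, settled at all times (K2 = 23000 M⁻¹)
    acid set free + free base ⇌ salt of the base, settled at all times (K3 = 7.0 × 10⁶ M⁻¹)
    electrophile ⇌ dormant form (K4 = 1.3, k4 = 0.0035 s⁻¹)
    crystals ⇌ target, rate k5*(cs5 - [target]) while solid is left; crystals form when [target] > cs5 (cs5 = 0.32 mM, k5 = 1.3 s⁻¹)
    solid base ⇌ free base, rate k6*(cs6 - [free base]) while solid is left; crystals form when [free base] > cs6 (cs6 = 0.91 mM, k6 = 0.0038 s⁻¹)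

- target is meant together with its crystals
- solid, in amounts per volume of the solution: crystals, solid base
- at the start none of the solid base is in solution
- what has gone from electrophile into another species counts as reacted, even if it can come back
- run time (flask): 6.0 min

- part of the electrophile that has reacted at 6.0 min
- share of the unused nucleophile that is free and not bound as protonated nucleophile, at 6.0 min

A bench rule of thumb treats the protonated nucleophile as a reservoir that holds [nucleophile] steady, which makes the loss of electrophile pseudo-first-order. In this flask, of the charge 1.50 mM, a part comes apart at the start into 0.235 mM of nucleophile and as much acid, and the rest stays protonated. The half-life of electrophile by step 1 at that [nucleophile] is then 0.410 min, and the rule puts 14.6 half-lives into the run.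

The rule ignores where the acid goes. Dissolved base meets acid and becomes salt, so while salt and acid stand at similar levels, [free base] sits near 1.43 × 10⁻⁴ mM, far below its solubility, and solid base enters at very nearly its full rate. I call that rate the base feed: the dissolution coefficient times the solubility, 0.207 mM min⁻¹.

The border of the rule is the ratio of acid release to feed. Step 1 starts by setting acid free at 1.69 mM min⁻¹, which is 8.16 times the feed, so I expect acid to pile up and [nucleophile] to fall. My reckoning stops at the base: up to 6.0 min the feed comes to 1.24 mM, which is 41.5% of the solid charged. It gives me no figure for either answer.

The forecast says 94% reacted, within 91% to 96.5%, and 11% free, within 8% to 14%. Its ground is that dissolving base “sets the pace and frees nucleophile again”. It counts about 1.26 mM of base dissolved, where I have 1.24 mM.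

This flask gives 93.8% reacted and 10.3% free. In this flask step 1 had 62% of its turnover up to 6.0 min behind it by 1.20 min, while acid stood at 0.663 mM at 0.600 min. Base dissolved steadily, 20% of its turnover up to 6.0 min by 1.20 min, and at 6.00 min acid stood at 0.379 mM with salt at 1.24 mM, against 1.24 mM from the feed. In the neighbour with 1.7 mM electrophile the feed is unchanged, and salt again stands at 1.24 mM. The feed leaves 75.6% of its larger solid charge, and that flask holds 76%, with acid at 1.31 mM and a free share of 3.21%.

The constants used here were drawn at random within sensible limits; the run is a simulation.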